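## Assumptions
- β-Cyclocitral, MeMgBr and dimethyl acetylenedicarboxylate (DMAD) are commercial.
- The target is in the normal drimane series: 1β,6α-diacetoxy-9α-hydroxydrim-7-ene-11,12-dial, with 5α-H and 10β-Me.
- (S)-Me-CBS gives the (R)-allylic alcohol by analogy with acetophenone. This should be confirmed by Mosher analysis.

## Retrosynthesis
1. The target comes from the 1β,6α-diol dialdehyde by acetylation. That comes from the diester by DIBAL, DMP and TBS removal.
2. The 9α-OH and Δ7 come from deconjugative α-hydroxylation of a Δ8 diester dienolate, attacking the face anti to the 10β-methyl.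
3. The 6α-OH and 5α-H come from α-face hydroboration of a Δ5 alkene.
4. Key step: a Diels–Alder of a 1-vinylcyclohexene diene with DMAD forms ring B in one step. It also delivers C8, C9, C11 and C12 and sets the quaternary C10 anti to a pseudo-axial 1β-OTBS.
5. Ring A, with the gem-dimethyl at C4, the C10 methyl and C5, comes from β-cyclocitral. C1 is the only externally installed stereocentre, set by a CBS reduction.

## Route

**Step 1**
Reactants: 1 β-cyclocitral; 2 methylmagnesium bromide
Product: 3 1-(2,6,6-trimethylcyclohex-1-en-1-yl)ethan-1-ol (racemic carbinol)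
Conditions: MeMgBr, THF, 0 °C → rt; aq. NH4Cl
Reagents that add atoms: MeMgBr, C[Mg]Br
Why: 1,2-Grignard addition to the enal installs the acetyl carbon pair, and the carbinol stereocentre is destroyed in the next step.

**Step 2**
Reactants: 3
Product: 4 1-(2,6,6-trimethylcyclohex-1-en-1-yl)ethan-1-one
Conditions: Dess–Martin periodinane, NaHCO3, CH2Cl2, rt
Reagents that add atoms: none
Why: Dess–Martin oxidation of the allylic secondary alcohol to the methyl ketone, with no new stereocentre.

**Step 3**
Reactants: 4
Product: 5 3-acetyl-2,4,4-trimethylcyclohex-2-en-1-one (C1 carbonyl in drimane numbering)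
Conditions: Cr(CO)6 (10 mol%), t-BuOOH, MeCN, 80 °C
Reagents that add atoms: t-BuOOH, CC(C)(C)OO (supplies the carbonyl O)
Why: Cr-catalysed γ-allylic C–H oxidation, as in β-ionone → 4-oxo-β-ionone. The ring CH2 is oxidised in preference to the vinylic CH3, and the product is achiral.

**Step 4**
Reactants: 5
Product: 6 1-[(3R)-3-hydroxy-2,6,6-trimethylcyclohex-1-en-1-yl]ethanone
Conditions: (S)-Me-CBS (10 mol%), BH3·SMe2, THF, −30 °C
Reagents that add atoms: none (hydride H only)
Why: Corey–Bakshi–Shibata reduction sets C1 as (R), which is 1β in the target. The conjugated ring ketone is less hindered than the twisted, shielded acetyl, which should be reduced much more slowly.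

**Step 5**
Reactants: 6
Product: 7 1-[(3R)-3-(tert-butyldimethylsilyloxy)-2,6,6-trimethylcyclohex-1-en-1-yl]ethanone
Conditions: TBSCl, imidazole, DMF, 40 °C
Reagents that add atoms: TBSCl, CC(C)(C)[Si](C)(C)Cl
Why: Silyl protection of the C1 alcohol without epimerisation. TBSCl/imidazole is used so that the acetyl does not form a silyl enol ether.

**Step 6**
Reactants: 7
Product: 8 1-[(3R)-3-(TBSO)-2,6,6-trimethylcyclohex-1-en-1-yl]ethan-1-ol (side-chain epimer mixture)
Conditions: LiAlH4, THF, 0 °C
Reagents that add atoms: none (hydride H only)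
Why: Hydride reduction of the hindered ketone. The carbinol stereocentre is irrelevant because it is removed in the next step.

**Step 7**
Reactants: 8
Product: 9 (3R)-3-(TBSO)-2,6,6-trimethyl-1-vinylcyclohexene (the diene)
Conditions: Burgess reagent, PhH, 50 °C
Reagents that add atoms: none (the reagent is lost as leaving-group fragments)
Why: Burgess dehydration is a syn-elimination. The only β-hydrogens are on the CH3, since C5 is fully substituted, so the terminal vinyl group forms regiospecifically.

**Step 8**
Reactants: 9; 10 dimethyl acetylenedicarboxylate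
Product: 11 dimethyl 1β-(TBSO)drima-5,8-diene-11,12-dioate
Conditions: DMAD (5 equiv), BHT, PhMe, 170 °C, sealed tube
Reagents that add atoms: DMAD, COC(=O)C#CC(=O)OC (all atoms are incorporated)
Why: Thermal [4+2] cycloaddition, with DMAD being symmetrical so there is no regiochemical issue. Proposed new method: the reaction proceeds through the twisted s-cis diene with the small linear alkyne, forming the C10 quaternary centre and C10–C9 bond. The pseudo-axial C1–OTBS (held axial by A(1,2) strain with the C10 methyl) blocks the β face, so C9 bonds α and the methyl ends up 10β. The closest known reaction types are Diels–Alder reactions of 2,6,6-trimethyl-1-vinylcyclohexenes and of 1,1-disubstituted dienes with reactive dienophiles.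

**Step 9**
Reactants: 11
Product: 12 dimethyl 1β-(TBSO)-6α-hydroxydrim-8-ene-11,12-dioate
Conditions: BH3·THF, −10 °C → rt; then H2O2, NaHCO3, THF/H2O
Reagents that add atoms: H2O2, OO (supplies the C6–OH oxygen)
Why: Hydroboration–oxidation of the electron-rich Δ5 alkene, with the electron-poor maleate alkene untouched. Syn addition from the α face (the β face is blocked by the 10β-Me and 4β-Me) puts B at C6 and H at C5, giving 5α-H and 6α-OH, as in Δ5-steroids → 6α-ol.

**Step 10**
Reactants: 12
Product: 13 dimethyl 1β,6α-bis(TBSO)drim-8-ene-11,12-dioate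
Conditions: TBSOTf, 2,6-lutidine, CH2Cl2, −78 → 0 °C
Reagents that add atoms: TBSOTf, CC(C)(C)[Si](C)(C)OS(=O)(=O)C(F)(F)F
Why: Silylation of the equatorial secondary alcohol, needed so the next step can use a strong base.

**Step 11**
Reactants: 13
Product: 14 dimethyl 1β,6α-bis(TBSO)-9α-hydroxydrim-7-ene-11,12-dioate
Conditions: LDA, THF, −78 °C; then 2-(phenylsulfonyl)-3-phenyloxaziridine, −78 °C
Reagents that add atoms: Davis oxaziridine, O=S(=O)(c1ccccc1)N1OC1c1ccccc1 (transfers O)
Why: γ-Deprotonation at C7 (only acidic H) gives the dienolate conjugated to the C11 ester. Davis α-hydroxylation at C9 is attacked from the α face, anti to the 10β-Me, giving 9α-OH and the conjugated Δ7 enoate.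

**Step 12**
Reactants: 14
Product: 15 1β,6α-bis(TBSO)drim-7-ene-9α,11,12-triol
Conditions: DIBAL-H (6 equiv), PhMe, −78 → 0 °C
Reagents that add atoms: none (hydride H only)
Why: Exhaustive 1,2-reduction of both esters. The free 9-OH consumes one equivalent, and the TBS ethers and tertiary alcohol are stable.

**Step 13**
Reactants: 15
Product: 16 1β,6α-bis(TBSO)-9α-hydroxydrim-7-ene-11,12-dial
Conditions: Dess–Martin periodinane (3 equiv), NaHCO3, CH2Cl2, rt
Reagents that add atoms: none
Why: Oxidation of both primary alcohols, the allylic C12–OH and the neopentyl C11–OH, to aldehydes. The tertiary 9-OH is untouched and C9 has no H to epimerise.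

**Step 14**
Reactants: 16
Product: 17 1β,6α,9α-trihydroxydrim-7-ene-11,12-dial
Conditions: HF·pyridine, pyridine, THF, 0 → 25 °C
Reagents that add atoms: none (H only)
Why: Buffered fluoride removes both TBS ethers without base-mediated aldehyde chemistry.

**Step 15**
Reactants: 17
Product: 18 target
Conditions: Ac2O, pyridine, DMAP, CH2Cl2, 0 °C
Reagents that add atoms: Ac2O, CC(=O)OC(C)=O
Why: DMAP-catalysed acetylation of the two secondary alcohols. The tertiary 9-OH is too hindered to react, and no stereocentre is touched.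

## Compound list
1 | β-cyclocitral | O=CC1=C(C)CCCC1(C)C | starting material
2 | methylmagnesium bromide | C[Mg]Br | starting material
3 | 1-(2,6,6-trimethylcyclohex-1-en-1-yl)ethan-1-ol | CC(O)C1=C(C)CCCC1(C)C | intermediate
4 | 1-(2,6,6-trimethylcyclohex-1-en-1-yl)ethanone | CC(=O)C1=C(C)CCCC1(C)C | intermediate
5 | 3-acetyl-2,4,4-trimethylcyclohex-2-en-1-one | CC(=O)C1=C(C)C(=O)CCC1(C)C | intermediate
6 | 1-[(3R)-3-hydroxy-2,6,6-trimethylcyclohex-1-en-1-yl]ethanone | CC(=O)C1=C(C)[C@H](O)CCC1(C)C | intermediate
7 | TBS ether of 6 | CC(=O)C1=C(C)[C@H](O[Si](C)(C)C(C)(C)C)CCC1(C)C | intermediate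
8 | 1-[(3R)-3-(TBSO)-2,6,6-trimethylcyclohex-1-en-1-yl]ethan-1-ol | CC(O)C1=C(C)[C@H](O[Si](C)(C)C(C)(C)C)CCC1(C)C | intermediate
9 | (3R)-3-(TBSO)-2,6,6-trimethyl-1-vinylcyclohexene | C=CC1=C(C)[C@H](O[Si](C)(C)C(C)(C)C)CCC1(C)C | intermediate
10 | dimethyl acetylenedicarboxylate | COC(=O)C#CC(=O)OC | starting material
11 | dimethyl 1β-(TBSO)drima-5,8-diene-11,12-dioate | C1=C2C(C)(C)CC[C@@H](O[Si](C)(C)C(C)(C)C)[C@]2(C)C(C(=O)OC)=C(C(=O)OC)C1 | intermediate
12 | dimethyl 1β-(TBSO)-6α-hydroxydrim-8-ene-11,12-dioate | O[C@H]1CC(C(=O)OC)=C(C(=O)OC)[C@@]2(C)[C@H](O[Si](C)(C)C(C)(C)C)CCC(C)(C)[C@H]12 | intermediate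
13 | dimethyl 1β,6α-bis(TBSO)drim-8-ene-11,12-dioate | CC(C)(C)[Si](C)(C)O[C@H]1CC(C(=O)OC)=C(C(=O)OC)[C@@]2(C)[C@H](O[Si](C)(C)C(C)(C)C)CCC(C)(C)[C@H]12 | intermediate
14 | dimethyl 1β,6α-bis(TBSO)-9α-hydroxydrim-7-ene-11,12-dioate | CC(C)(C)[Si](C)(C)O[C@H]1C=C(C(=O)OC)[C@](O)(C(=O)OC)[C@@]2(C)[C@H](O[Si](C)(C)C(C)(C)C)CCC(C)(C)[C@H]12 | intermediate
15 | 1β,6α-bis(TBSO)drim-7-ene-9α,11,12-triol | CC(C)(C)[Si](C)(C)O[C@H]1C=C(CO)[C@](O)(CO)[C@@]2(C)[C@H](O[Si](C)(C)C(C)(C)C)CCC(C)(C)[C@H]12 | intermediate
16 | 1β,6α-bis(TBSO)-9α-hydroxydrim-7-ene-11,12-dial | CC(C)(C)[Si](C)(C)O[C@H]1C=C(C=O)[C@](O)(C=O)[C@@]2(C)[C@H](O[Si](C)(C)C(C)(C)C)CCC(C)(C)[C@H]12 | intermediate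
17 | 1β,6α,9α-trihydroxydrim-7-ene-11,12-dial | O[C@H]1C=C(C=O)[C@](O)(C=O)[C@@]2(C)[C@H](O)CCC(C)(C)[C@H]12 | intermediate
18 | 1β,6α-diacetoxy-9α-hydroxydrim-7-ene-11,12-dial | CC(=O)O[C@H]1C=C(C=O)[C@](O)(C=O)[C@@]2(C)[C@H](OC(C)=O)CCC(C)(C)[C@H]12 | target

## Totals
Total steps: 15. Longest linear sequence: 15, from β-cyclocitral. DMAD and MeMgBr are simple one-step partners, so there is no convergent branch.

## Three steps most likely to fail
1. **Step 8 (Diels–Alder).** The diene is twisted and 1,1-disubstituted at the terminus, so the cycloaddition may not go.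
   Fallback (different approach): build the decalin from (S)-Wieland–Miescher ketone. Ketalise the saturated ketone, do deconjugative t-BuOK/MeI dimethylation to the 4,4-dimethyl-Δ5 compound, then Wolff–Kishner and Δ5 hydroboration for 6α-OH. Install C1 oxygen by Δ1-enone epoxidation and reductive opening, and build C7=C8 and C9 from the ring-B ketone by formylation and cyanohydrin chemistry.
2. **Step 11 (C9 hydroxylation).** The α-attack is next to the quaternary C10, so the oxidant may attack at C7 instead or trigger elimination of the 6-OTBS group.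
   Fallback (different approach): isomerise the Δ8 diester to the Δ7, 9-H diester and carry it through DIBAL and DMP to the 9-deoxy dial. Then install 9α-OH late by forming the dienol silyl ether (TBSOTf/Et3N) and oxidising it with DMDO, as in polygodial → warburganal chemistry.
3. **Step 4 (CBS chemoselectivity and ee).** The acetyl competes with the ring ketone for reduction.
   Fallback (different approach): use the β-cyclogeranyl TBS ether instead. Do the γ-oxidation and the CBS reduction on its single ketone, then unmask the side chain (TBAF, Dess–Martin, Ph3P=CH2) to reach diene 9.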